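Everything rests on cutting the C5–C10 ring-fusion bond and the C8–C9 bond, both in ring B. These two σ-bonds carry the contiguous stereocentres C5, C10 and C9, so a single intramolecular Diels–Alder reaction of an acyclic trienoate closes ring B as a cyclohexene and ring A through the C1–C4 tether, fixing the trans fusion and the C9 side-chain carbon relative to a C3 centre set beforehand. The precursor joins an (E)-3-methyl enoate (C9=C10, ester = C11) through four carbons, bearing the C3 acetoxy group and the C4 gem-dimethyl unit, to a (Z)-2-silyloxy diene (C5–C8) whose oxygen at C7 is later traded for the C7=C8 alkene.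

Key step: step 7

Remarks on the chemistry:
- α/β and atom numbers follow drimane/labdane numbering (C10 methyl β). Commercial methyl geranate is taken as the pure (2E) isomer.
- Assumption for step 2: the SEGPHOS enantiomer is the one that delivers the (6S)-carbinol, to be confirmed by Mosher ester analysis of 5.
- Design choices: the C3 oxygen is carried as its acetate through the cycloaddition, is cleaved without an extra step in hydride step 11, and is put back in the last step. The dienol ether is a TBS ether so that it survives prolonged heating.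

Step 1
Reactants: 1 methyl geranate (methyl (2E)-3,7-dimethylocta-2,6-dienoate)
Product: 3 methyl (2E)-3-methyl-6-oxohex-2-enoate, via ozonide 2 (not isolated)
Conditions: O3 (to consumption of 1), CH2Cl2, –78 °C; then Me2S, –78 °C → rt
Reagents that add atoms: ozone, [O-][O+]=O
Why: Ozonolysis (Criegee mechanism) with reductive work-up should cleave only the electron-rich trisubstituted C6=C7 bond, because the C2=C3 bond is deactivated toward electrophilic ozone by conjugation with the ester and keeps its (E) geometry.

Step 2
Reactants: 3 methyl (2E)-3-methyl-6-oxohex-2-enoate; 4 3-methylbuta-1,2-diene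
Product: 5 methyl (2E,6S)-6-hydroxy-3,7,7-trimethylnona-2,8-dienoate
Conditions: preformed cyclometalated π-allyl iridium C,O-benzoate catalyst (5 mol%; from [Ir(cod)Cl]2, SEGPHOS, 4-cyano-3-nitrobenzoic acid, Cs2CO3, allyl acetate), 4 (2 equiv), i-PrOH (2 equiv), toluene, 50 °C
Reagents that add atoms: none
Why: Iridium-catalysed transfer-hydrogenative carbonyl reverse prenylation (Krische type), in which an iridium hydride from isopropanol adds to the allene and the resulting 1,1-dimethylallyl iridium species attacks the aldehyde at its substituted terminus through a closed chair transition state, the chiral bisphosphine selecting the aldehyde face and so setting C6 (future C3) as S while the enoate is untouched.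

Step 3
Reactants: 5 methyl (2E,6S)-6-hydroxy-3,7,7-trimethylnona-2,8-dienoate
Product: 6 methyl (2E,6S)-6-acetoxy-3,7,7-trimethylnona-2,8-dienoate
Conditions: Ac2O, pyridine, DMAP (cat.), CH2Cl2, rt
Reagents that add atoms: acetic anhydride, CC(=O)OC(C)=O
Why: DMAP-catalysed acylation (nucleophilic catalysis) of the hindered neopentyl-type secondary alcohol leaves the stereocentre untouched and blocks retro-aldol cleavage of the β-oxygenated aldehyde made next.

Step 4
Reactants: 6 methyl (2E,6S)-6-acetoxy-3,7,7-trimethylnona-2,8-dienoate
Product: 8 methyl (2E,6S)-6-acetoxy-3,7,7-trimethyl-8-oxooct-2-enoate, via diol 7 (not isolated)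
Conditions: OsO4 (2 mol%), NaIO4 (4 equiv), 2,6-lutidine (2 equiv), dioxane/H2O (3:1), rt
Reagents that add atoms: sodium periodate, [Na+].[O-]I(=O)(=O)=O (terminal oxidant; its oxygen reaches C8 through catalytic osmium tetroxide, O=[Os](=O)(=O)=O)
Why: Lemieux–Johnson cleavage, in which OsO4 should dihydroxylate the monosubstituted vinyl group far faster than the electron-poor trisubstituted enoate and periodate cleaves the diol to an aldehyde that has no α-hydrogen and so cannot epimerise or eliminate.

Step 5
Reactants: 8 methyl (2E,6S)-6-acetoxy-3,7,7-trimethyl-8-oxooct-2-enoate; 9 diethyl (2-oxobutyl)phosphonate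
Product: 10 methyl (2E,6S,8E)-6-acetoxy-3,7,7-trimethyl-10-oxododeca-2,8-dienoate
Conditions: LiCl (1.2 equiv), DBU (1.1 equiv), MeCN, rt
Reagents that add atoms: none
Why: Horner–Wadsworth–Emmons olefination under Masamune–Roush conditions, where the stabilised β-keto phosphonate should give the (E)-enone through reversible addition and the favoured anti oxaphosphetane, under a base mild enough to spare the acetate.

Step 6
Reactants: 10 methyl (2E,6S,8E)-6-acetoxy-3,7,7-trimethyl-10-oxododeca-2,8-dienoate
Product: 11 methyl (2E,6S,8E,10Z)-6-acetoxy-10-(tert-butyldimethylsilyloxy)-3,7,7-trimethyldodeca-2,8,10-trienoate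
Conditions: TBSOTf (1.3 equiv), Et3N (2 equiv), CH2Cl2, –78 → 0 °C
Reagents that add atoms: tert-butyldimethylsilyl trifluoromethanesulfonate, CC(C)(C)[Si](C)(C)OS(=O)(=O)C(F)(F)F
Why: Soft enolisation with O-silylation can only remove a C11 hydrogen (C7 is quaternary, so no γ-enolisation), giving the cross-conjugated 2-silyloxy diene, and the (Z) isomer with the C12 methyl away from the vinyl group is expected to prevail by allylic strain.

Step 7
Reactants: 11 methyl (2E,6S,8E,10Z)-6-acetoxy-10-(tert-butyldimethylsilyloxy)-3,7,7-trimethyldodeca-2,8,10-trienoate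
Product: 12 methyl 3β-acetoxy-7-(tert-butyldimethylsilyloxy)-8αH-drim-6-en-11-oate
Conditions: degassed toluene (0.01 M), BHT (0.2 equiv), Et3N (0.5 equiv), sealed silanised tube, 180 °C
Reagents that add atoms: none
Why: Concerted but asynchronous thermal [4+2] cycloaddition in which the electron-rich (Z)-2-silyloxy diene (C5=C6–C7=C8) adds suprafacially to the (E)-enoate (C9=C10); the four-carbon tether enforces the fused regiochemistry although the C7 oxygen polarises the diene toward C8, which is why a forcing temperature is planned. The closest known reaction type is the thermal intramolecular Diels–Alder reaction of terminally activated deca-2,8,10-trienoates and of enone-derived silyloxy dienes with tethered enoates. Ring B closes as the new cyclohexene of the cycloaddition, and ring A closes as the six-membered tether ring (C10–C1–C2–C3–C4–C5) in the fused type 1 mode, helped by the gem-dimethyl group at C4. C9 and C10 follow from the (E)-enoate geometry (ester cis to methyl), C5 relative to C10 from the ester-endo, tether-anti transition state that gives the trans fusion, C8 from the (Z)-enol ether (methyl outside) combined with endo addition, and all four relative to C3 from the chair-like tether with the acetoxy group equatorial. The step needs endo and π-facial selectivity; the endo preference of the ester and the equatorial placement of the C3 substituent beside the quaternary C4 are what the substrate offers, and this is where the route carries its risk.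

Step 8
Reactants: 12 methyl 3β-acetoxy-7-(tert-butyldimethylsilyloxy)-8αH-drim-6-en-11-oate
Product: 13 methyl 3β-acetoxy-7-oxo-8αH-driman-11-oate
Conditions: 1 M HCl, THF, 0 °C → rt
Reagents that add atoms: none
Why: Acid hydrolysis of the silyl enol ether (protonation at C6, loss of silanol) should unmask the C7 ketone without touching the acetate or methyl ester, and any epimerisation at C8 is harmless because C8 becomes sp2 in step 9.

Step 9
Reactants: 13 methyl 3β-acetoxy-7-oxo-8αH-driman-11-oate
Product: 14 methyl 3β-acetoxy-7-(trifluoromethylsulfonyloxy)drim-7-en-11-oate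
Conditions: Tf2O (1.5 equiv), 2,6-di-tert-butyl-4-methylpyridine (2 equiv), CH2Cl2, 0 °C → rt
Reagents that add atoms: trifluoromethanesulfonic anhydride, O=S(=O)(OS(=O)(=O)C(F)(F)F)C(F)(F)F
Why: O-triflation of the ketone with a hindered pyridine base (Stang conditions) should favour the more substituted C7=C8 enol triflate, the direction that also points away from the trans ring-fusion carbon C5, and it erases the C8 stereocentre.

Step 10
Reactants: 14 methyl 3β-acetoxy-7-(trifluoromethylsulfonyloxy)drim-7-en-11-oate
Product: 15 methyl 3β-acetoxydrim-7-en-11-oate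
Conditions: Pd(OAc)2 (5 mol%), PPh3 (10 mol%), HCO2H (2 equiv), Bu3N (3 equiv), DMF, 60 °C
Reagents that add atoms: none
Why: Palladium-catalysed formate reduction of the enol triflate (oxidative addition, formate exchange, decarboxylation, reductive elimination) replaces the triflate by hydrogen without moving the double bond, and the weak amine base cannot deprotonate C9.

Step 11
Reactants: 15 methyl 3β-acetoxydrim-7-en-11-oate
Product: 16 drim-7-ene-3β,11-diol
Conditions: LiAlH4 (3 equiv), THF, 0 °C → rt
Reagents that add atoms: none
Why: Hydride reduction converts the hindered C11 ester into the primary alcohol and cleaves the C3 acetate in the same operation, hydride addition being faster than deprotonation at C9 and the isolated alkene being inert.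

Step 12
Reactants: 16 drim-7-ene-3β,11-diol
Product: 17 3β-hydroxydrim-7-en-11-al
Conditions: TEMPO (10 mol%), PhI(OAc)2 (1.2 equiv), CH2Cl2, rt
Reagents that add atoms: none
Why: Oxoammonium-mediated oxidation is strongly selective for primary over hindered secondary alcohols, so only C11 should be oxidised, and the nearly neutral medium should leave the C9 centre and the C7=C8 position alone.

Step 13
Reactants: 17 3β-hydroxydrim-7-en-11-al
Product: 18 13,14,15,16-tetranorlabda-7,11-dien-3β-ol (drim-7-en-3β-ol bearing a 9β-vinyl group)
Conditions: Ph3PCH3Br (3.0 equiv), KN(SiMe3)2 (2.8 equiv), THF, –78 → 0 °C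
Reagents that add atoms: methyltriphenylphosphonium bromide, C[P+](c1ccccc1)(c1ccccc1)c1ccccc1.[Br-]
Why: Wittig methylenation with a non-stabilised ylide, in which the excess ylide takes up the C3 hydroxyl proton and carbonyl addition at low temperature should outrun enolisation at C9.

Step 14
Reactants: 19 methyl acetoacetate
Product: 20 methyl (2E)-3-(trifluoromethylsulfonyloxy)but-2-enoate
Conditions: Tf2O (1.5 equiv), aqueous Me4NOH (25%, 3 equiv), hexane, 5 °C
Reagents that add atoms: trifluoromethanesulfonic anhydride, O=S(=O)(OS(=O)(=O)C(F)(F)F)C(F)(F)F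
Why: Biphasic Schotten–Baumann O-triflation of the β-keto ester, where the non-coordinating tetramethylammonium counter-ion lets the enolate react from its dipole-minimised form and should give the (E)-enol triflate with the triflate trans to the ester.

Step 15
Reactants: 18 13,14,15,16-tetranorlabda-7,11-dien-3β-ol; 20 methyl (2E)-3-(trifluoromethylsulfonyloxy)but-2-enoate
Product: 22 methyl 3β-hydroxylabda-7,13E-dien-15-oate, via alkylborane 21 (not isolated)
Conditions: 9-BBN (2.5 equiv; the excess allows for O-borylation of the C3 hydroxyl), THF, 0 °C → rt; then 20 (1.3 equiv), PdCl2(dppf) (5 mol%), K3PO4 (3 equiv), dioxane, 65 °C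
Reagents that add atoms: none
Why: Anti-Markovnikov hydroboration with 9-BBN is selective for the terminal vinyl group over the hindered C7=C8 bond, and the B-alkyl Suzuki–Miyaura coupling proceeds with retention at the enol triflate carbon, which fixes the 13E geometry.

Step 16
Reactants: 22 methyl 3β-hydroxylabda-7,13E-dien-15-oate
Product: 23 3β-hydroxylabda-7,13E-dien-15-oic acid
Conditions: LiOH (5 equiv), THF/MeOH/H2O (2:1:1), 50 °C; then 1 M HCl to pH 3
Reagents that add atoms: lithium hydroxide, [Li+].[OH-]
Why: Saponification by acyl–oxygen cleavage frees the acid while no acetate is yet present, and the carboxylate formed should resist isomerisation so the 13E geometry and C9 are kept.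

Step 17
Reactants: 23 3β-hydroxylabda-7,13E-dien-15-oic acid
Product: 25 3β-acetoxylabda-7,13E-dien-15-oic acid (target), via mixed anhydride 24 (not isolated)
Conditions: Ac2O (4 equiv), pyridine, DMAP (cat.), rt; then H2O/THF, rt
Reagents that add atoms: acetic anhydride, CC(=O)OC(C)=O
Why: DMAP-catalysed O-acetylation of the C3 hydroxyl with retention, the carboxyl group passing through its mixed acetic anhydride, which the aqueous quench should hydrolyse at the unhindered acetyl carbonyl to return the free acid.

Compound list
1 | methyl geranate, methyl (2E)-3,7-dimethylocta-2,6-dienoate | COC(=O)/C=C(\C)CCC=C(C)C | starting material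
2 | ozonide of 1 at C6=C7, methyl (2E)-5-(5,5-dimethyl-1,2,4-trioxolan-3-yl)-3-methylpent-2-enoate | COC(=O)/C=C(\C)CCC1OOC(C)(C)O1 | intermediate (not isolated)
3 | methyl (2E)-3-methyl-6-oxohex-2-enoate | COC(=O)/C=C(\C)CCC=O | intermediate
4 | 3-methylbuta-1,2-diene | CC(C)=C=C | starting material
5 | methyl (2E,6S)-6-hydroxy-3,7,7-trimethylnona-2,8-dienoate | COC(=O)/C=C(\C)CC[C@H](O)C(C)(C)C=C | intermediate
6 | methyl (2E,6S)-6-acetoxy-3,7,7-trimethylnona-2,8-dienoate | COC(=O)/C=C(\C)CC[C@H](OC(C)=O)C(C)(C)C=C | intermediate
7 | methyl (2E,6S)-6-acetoxy-8,9-dihydroxy-3,7,7-trimethylnon-2-enoate (C8 epimers) | COC(=O)/C=C(\C)CC[C@H](OC(C)=O)C(C)(C)C(O)CO | intermediate (not isolated)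
8 | methyl (2E,6S)-6-acetoxy-3,7,7-trimethyl-8-oxooct-2-enoate | COC(=O)/C=C(\C)CC[C@H](OC(C)=O)C(C)(C)C=O | intermediate
9 | diethyl (2-oxobutyl)phosphonate | CCC(=O)CP(=O)(OCC)OCC | starting material
10 | methyl (2E,6S,8E)-6-acetoxy-3,7,7-trimethyl-10-oxododeca-2,8-dienoate | COC(=O)/C=C(\C)CC[C@H](OC(C)=O)C(C)(C)/C=C/C(=O)CC | intermediate
11 | methyl (2E,6S,8E,10Z)-6-acetoxy-10-(tert-butyldimethylsilyloxy)-3,7,7-trimethyldodeca-2,8,10-trienoate | COC(=O)/C=C(\C)CC[C@H](OC(C)=O)C(C)(C)/C=C/C(O[Si](C)(C)C(C)(C)C)=C/C | intermediate
12 | methyl 3β-acetoxy-7-(tert-butyldimethylsilyloxy)-8αH-drim-6-en-11-oate | CC(=O)O[C@H]1CC[C@]2(C)[C@@H](C(=O)OC)[C@@H](C)C(O[Si](C)(C)C(C)(C)C)=C[C@H]2C1(C)C | intermediate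
13 | methyl 3β-acetoxy-7-oxo-8αH-driman-11-oate | CC(=O)O[C@H]1CC[C@]2(C)[C@@H](C(=O)OC)[C@@H](C)C(=O)C[C@H]2C1(C)C | intermediate
14 | methyl 3β-acetoxy-7-(trifluoromethylsulfonyloxy)drim-7-en-11-oate | CC(=O)O[C@H]1CC[C@]2(C)[C@@H](C(=O)OC)C(C)=C(OS(=O)(=O)C(F)(F)F)C[C@H]2C1(C)C | intermediate
15 | methyl 3β-acetoxydrim-7-en-11-oate | CC(=O)O[C@H]1CC[C@]2(C)[C@@H](C(=O)OC)C(C)=CC[C@H]2C1(C)C | intermediate
16 | drim-7-ene-3β,11-diol | O[C@H]1CC[C@]2(C)[C@@H](CO)C(C)=CC[C@H]2C1(C)C | intermediate
17 | 3β-hydroxydrim-7-en-11-al | O[C@H]1CC[C@]2(C)[C@@H](C=O)C(C)=CC[C@H]2C1(C)C | intermediate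
18 | 13,14,15,16-tetranorlabda-7,11-dien-3β-ol | O[C@H]1CC[C@]2(C)[C@@H](C=C)C(C)=CC[C@H]2C1(C)C | intermediate
19 | methyl acetoacetate | COC(=O)CC(C)=O | starting material
20 | methyl (2E)-3-(trifluoromethylsulfonyloxy)but-2-enoate | COC(=O)/C=C(\C)OS(=O)(=O)C(F)(F)F | intermediate
21 | 12-(9-borabicyclo[3.3.1]nonan-9-yl)-13,14,15,16-tetranorlabd-7-en-3β-ol | O[C@H]1CC[C@]2(C)[C@@H](CCB3C4CCCC3CCC4)C(C)=CC[C@H]2C1(C)C | intermediate (not isolated)
22 | methyl 3β-hydroxylabda-7,13E-dien-15-oate | O[C@H]1CC[C@]2(C)[C@@H](CC/C(C)=C/C(=O)OC)C(C)=CC[C@H]2C1(C)C | intermediate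
23 | 3β-hydroxylabda-7,13E-dien-15-oic acid | O[C@H]1CC[C@]2(C)[C@@H](CC/C(C)=C/C(=O)O)C(C)=CC[C@H]2C1(C)C | intermediate
24 | acetic 3β-acetoxylabda-7,13E-dien-15-oic anhydride | CC(=O)O[C@H]1CC[C@]2(C)[C@@H](CC/C(C)=C/C(=O)OC(C)=O)C(C)=CC[C@H]2C1(C)C | intermediate (not isolated)
25 | 3β-acetoxylabda-7,13E-dien-15-oic acid | CC(=O)O[C@H]1CC[C@]2(C)[C@@H](CC/C(C)=C/C(=O)O)C(C)=CC[C@H]2C1(C)C | target

Total step count: 17. Longest linear sequence: 16 steps (steps 1–13 and 15–17; step 14 makes the coupling partner).

Steps most likely to fail

Step 7. The cycloaddition may pass through the exo transition state (cis ring fusion) or show only a weak facial preference, because in the chair-like endo mode the C10 methyl comes syn-axial to the β-methyl on C4 and the equatorial bias of the C3 substituent next to a quaternary carbon is modest. Loss of the silyl group may also compete at the temperature this electronically mismatched pair needs. The fallback sets out from enone 10 and comes back at ketone 13. Enone 10 would be enolised with KN(SiMe3)2 at –78 °C and trapped with Ac2O to give the acid-stable dienyl acetate methyl (2E,6S,8E,10Z)-6,10-diacetoxy-3,7,7-trimethyldodeca-2,8,10-trienoate F1. This would be cyclised under Lewis acid promotion (EtAlCl2, CH2Cl2, –20 °C → rt), where coordination of the ester raises the endo preference and permits a low temperature, to give the enol acetate adduct methyl 3β,7-diacetoxy-8αH-drim-6-en-11-oate F2. Selective methanolysis of the reactive enol acetate (K2CO3, MeOH, 0 °C), which should spare the hindered C3 acetate, returns 13.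

Step 9. Proton loss from C6 may compete with proton loss from C8, so that the triflate forms with the C6=C7 regiochemistry. The fallback sets out from ketone 13 and comes back at triflate 14. The regiochemistry would be settled under equilibrating silylation (TMSCl, NaI, Et3N, MeCN, rt), which should give the more substituted silyl enol ether methyl 3β-acetoxy-7-(trimethylsilyloxy)drim-7-en-11-oate F3. Fluoride-triggered exchange (CsF, PhNTf2, DME, rt) then transfers the triflyl group to the same oxygen without moving the double bond and gives 14.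

Step 13. The basic ylide may deprotonate the aldehyde at C9, which is both α to the carbonyl and allylic, leading to epimerisation or migration of the C7=C8 bond into conjugation. The fallback sets out from aldehyde 17 and comes back at alkene 18 by a Peterson olefination. The weakly basic organocerium reagent from Me3SiCH2MgCl and CeCl3 (THF, –78 °C) would add to the aldehyde to give the β-hydroxysilane 12-(trimethylsilyl)-13,14,15,16-tetranorlabd-7-ene-3β,11-diol F4 as a mixture at C11. Syn elimination with KH (THF, 0 °C → rt), at a stage where no acidic C9 hydrogen remains, gives 18.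

Further compounds
F1 | step 7 | methyl (2E,6S,8E,10Z)-6,10-diacetoxy-3,7,7-trimethyldodeca-2,8,10-trienoate | COC(=O)/C=C(\C)CC[C@H](OC(C)=O)C(C)(C)/C=C/C(OC(C)=O)=C/C
F2 | step 7 | methyl 3β,7-diacetoxy-8αH-drim-6-en-11-oate | CC(=O)O[C@H]1CC[C@]2(C)[C@@H](C(=O)OC)[C@@H](C)C(OC(C)=O)=C[C@H]2C1(C)C
F3 | step 9 | methyl 3β-acetoxy-7-(trimethylsilyloxy)drim-7-en-11-oate | CC(=O)O[C@H]1CC[C@]2(C)[C@@H](C(=O)OC)C(C)=C(O[Si](C)(C)C)C[C@H]2C1(C)C
F4 | step 13 | 12-(trimethylsilyl)-13,14,15,16-tetranorlabd-7-ene-3β,11-diol (C11 epimers) | O[C@H]1CC[C@]2(C)[C@@H](C(O)C[Si](C)(C)C)C(C)=CC[C@H]2C1(C)C
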